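# Proposed total synthesis of CNP0154953.1 (compound 23)

## Analysis of the target

Compound 23 is a dimer of two (2R,3R)-2-phenylchroman-3,5,7-triol units joined by one bond between C4 of the upper unit and C8' of the lower unit. The upper unit consists of ring A (the trioxygenated benzo ring), ring C (the pyran) and ring B (phenyl on C2); the lower unit consists of ring D (benzo ring), ring F (pyran) and ring E (phenyl on C2'). There are five stereocentres: C2, C3 and C4 in ring C (2R,3R,4R; phenyl and hydroxyl cis, hydroxyl and the ring D substituent trans) and C2' and C3' in ring F (2R,3R; cis). The two sets are separated by the flat ring D, so neither can control the other. Both 2,3-cis arrangements are the less stable ones and cannot be reached by equilibration, so each has to be set kinetically. The sensitive elements are the phenolic hydroxyls on very electron-rich rings (oxidation, substitution at C6, C8 and C6'), the C4–C8' bond (acid protonates ring D and expels a C4 benzylic cation) and the benzylic C2–O1 and C2'–O1' ether bonds. The hard part is the C3–C4 region: C4 is a diarylmethine flanked by the C5 oxygen and by both ortho oxygens of ring D, it must be formed with defined configuration next to C3, and the link must go to C8' and not to C6'. The strategy rests on two features of ring C. C4 is benzylic to ring A and ortho to O1, so C4, C4a, C8a and O1 are the four atoms of a latent ortho-quinone methide. C3 carries oxygen next to C2, so C3 and C2 can be the α-carbon and the carbonyl carbon of an α-oxygenated aldehyde; joining the two fragments forms C3–C4 and O1–C2 and closes ring C.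

## Retrosynthetic reasoning

**23 back to 21.** All phenols and the C3' hydroxyl are carried as benzyl ethers and the C3 hydroxyl as a silyl ether. The O–benzyl bonds are cut last (22 to 23) because hydrogenolysis is neutral and leaves nothing to separate from a polar hexol. The O–Si bond is cut just before (21 to 22) so that fluoride never meets free phenols.

**21 back to 20 (O1–C2).** C2 is a secondary benzylic carbon that carries an unactivated phenyl ring, so it is a good site for an SN2 displacement by the ring A hydroxyl. The forward reaction is a Mitsunobu ring closure with inversion; the open-chain precursor 20 must therefore have its C2 hydroxyl and C3 silyloxy group 1,2-anti.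

**20 back to 18 (C2–ring B).** Cutting the bond between C2 and the phenyl ring turns C2 into an aldehyde carbon, masked as the lactol 18. The forward reaction opens the lactol to the phenoxide aldehyde 19 and adds a phenyl nucleophile under non-chelation control.

**18 back to 13 and 14 (C3–C4 and O1–C2, the key disconnection).** Cutting C3–C4 and the lactol C–O bond gives the two-carbon aldehyde 14 and the quinone methide 15, which is the dehydration product of carbinol 13. This is the only place where one operation makes a ring, two skeletal bonds and two stereocentres (C3 and C4) under external control. In the forward direction the enamine 16 of 14 adds to C4 of 15, the released aldehyde 17 closes to 18, and a chiral secondary amine has to fix C3 and, through the transition state, C4.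

**13 back to 7 and 10 (C4–C8').** The carbinol carbon is bonded to two aryl rings; cutting the bond to C8' gives aryllithium 11 (from bromide 7) and aldehyde 10. The bromine fixes the link at C8', and the configuration of the carbinol does not matter because it is lost in 15. Ring A must carry the only free hydroxyl in 13 but cannot carry it during the organolithium addition, so it is masked as an allyl ether (12) and released under neutral conditions.

**10 back to 8.** The aldehyde comes from 8 by dibenzylation of the two more reactive hydroxyls (9) and allylation of the remaining hydrogen-bonded one.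

**7 back to 5.** The bromine (7 from 6) and the C3' benzyl ether (6 from 5) are added to the finished lower monomer, where C8' is the most nucleophilic ring position.

**5 back to 1 and 3 (C4'–C4a', then C2'–O1').** Cutting C4'–C4a' gives the epoxy ether 4, whose two stereocentres are carried unchanged into ring F. Cutting the C2'–O1' bond of 4 gives phenol 3 and epoxy alcohol 2, joined with inversion. 2 comes from racemic 1 by an asymmetric epoxidation that also resolves it. The whole lower unit thus takes its configuration from one reagent-controlled step.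

## Alternatives that were turned down

**Alternative 1: two-directional syn-phenylation.** Both C2–phenyl bonds are cut at once.

- Key step: the substrate is the bis(2,3-epoxide) A2, in which each pyran ring is an acetal-type epoxide with oxygen on the face that the C3 hydroxyl occupies in 23. A phenylaluminium Lewis acid would open each epoxide at the acetal carbon and deliver phenyl on the same face (retention), giving the 5,7,5',7'-tetra-O-benzyl ether A1, one hydrogenolysis from 23.
- For it: two C–C bonds, two hydroxyls and both cis relationships in one operation, and a short end game. On step economy after the key step it is stronger than the chosen route, which needs an addition and a ring closure to place the upper phenyl.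
- Against it: A2 has to be made by epoxidising two enol ether double bonds. In the upper ring the C4 substituent can steer the oxidant to the opposite face. The lower ring has no stereocentre (C4' is a methylene group), so C2' and C3' would form on either face and a mixture of diastereomers is to be expected. C4 would still have to be made enantiopure. Epoxides whose carbon is also an acetal carbon next to an aryloxy group are very labile, and A2 has two.
- Comparison: the chosen strategy gives up the double phenylation but sets C2'/C3' by an asymmetric epoxidation with stereospecific follow-up and C3/C4 under catalyst control, so no stereocentre depends on a remote one.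

**Alternative 2: late epoxy ether closure of the lower ring.** The lower pyran is closed last by cutting C4'–C4a'.

- Key step: A4 is the complete benzylated upper flavan whose C4 aryl group (the future ring D) carries an ether oxygen bound to a (phenyl)(oxiranyl)methyl group. A Lewis acid would activate the terminal epoxide, the ring D carbon ortho to the ether oxygen would attack C4', and A3, the pentabenzyl ether with a free C3' hydroxyl, would result.
- For it: the closure is stereospecific (C2' and C3' come in from an enantiopure epoxy alcohol and are not touched) and only one ring D carbon can reach. On diastereoselectivity in the key step it is stronger than the chosen route, which has to create two stereocentres there.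
- Against it: the disconnection simplifies the easier half. The upper flavan with its C4 stereocentre must exist first, and this plan does not say how. The ether would be made by substitution with a phenol oxygen next to the bulky C4 substituent. The Lewis acid acts on a molecule that already contains the acid-labile C4–C8' bond and two nucleophilic ring A positions (C6, C8) that can intercept the epoxide.
- Comparison: the chosen route uses the same epoxide–arene closure, but on the small ether 4 in step 3, where no interflavan bond exists and failure is cheap, and spends its key step on the C3–C4 problem that Alternative 2 leaves open.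

**Alternative 3: cation–arene closure of ring C.** Ring C is closed by cutting C4–C4a.

- Key step: the open-chain carbinol A6 has the C2–O1 ether and the C3 benzyloxy group in place, with C2 and C3 taken from a three-carbon chiral-pool aldehyde, and carries the lower flavan on C4. A Lewis acid would ionise either carbinol epimer to one cation stabilised by ring D, and an ortho carbon of the symmetrical 3,5-bis(benzyloxy)phenyl ether would attack it to give the hexabenzyl ether A5.
- For it: it is stereoconvergent at the carbinol, the nucleophilic ring is symmetrical, C2 is already set, and A5 needs only hydrogenolysis. On end-game length and on the security of C2 it is stronger than the chosen route.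
- Against it: C4 is decided in a cyclisation onto a freely rotating acyclic cation, and no element can be named that enforces the 3,4-trans result (in ring C of 23 the ring D substituent is axial when the C2 phenyl is equatorial, so the product-like transition state is not the obviously preferred one). The cation has ether oxygens on C3 and C2 that can participate or be lost. A6 needs a long linear sequence, including an aryl ether at a secondary benzylic carbon and the addition of 11 to an α,β-dioxygenated aldehyde, so 7 must be made anyway.
- Comparison: the chosen route shares the convergent C4 electrophile (both epimers of 13 give 15) but lets a catalyst-bound nucleophile build C3 at the same time and control the sense of attack. The price is the later stereochemical work at C2 (steps 11 and 12).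

Key step: step 10

Assumption: quinone methide 15 is taken to react through the same open transition state as simpler ortho-quinone methides, so that the (S)-configured amine gives the (3R,4R) lactol; 1 is used as the racemate and resolved in step 1.

## Route

Step 1
Reactants: 1 rac-1-phenylprop-2-en-1-ol
Product: 2 (S)-[(R)-oxiran-2-yl](phenyl)methanol (erythro)
Conditions: Ti(OiPr)4 (15 mol%), L-(+)-DIPT (18 mol%), TBHP (0.45 equiv), 4 Å MS, CH2Cl2, −20 °C
Reagents that add atoms: tert-butyl hydroperoxide, CC(C)(C)OO
Why: Sharpless asymmetric epoxidation run as a kinetic resolution: with L-(+)-DIPT the (R)-enantiomer of 1 should be epoxidised much faster than the (S)-enantiomer, which is left behind, and the titanium-bound alkoxide directs oxygen to one alkene face, so the erythro epoxy alcohol forms with both centres set by the reagent; substoichiometric oxidant keeps conversion below one half.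

Step 2
Reactants: 2 (S)-[(R)-oxiran-2-yl](phenyl)methanol; 3 3,5-bis(benzyloxy)phenol
Product: 4 (R)-2-[(R)-[3,5-bis(benzyloxy)phenoxy](phenyl)methyl]oxirane (threo)
Conditions: PPh3, DIAD, THF, 0 °C → rt
Reagents that add atoms: none
Why: Mitsunobu etherification; the phenol displaces the activated secondary hydroxyl by SN2 with inversion, turning the erythro alcohol into the threo ether, and the electron-withdrawing epoxide next to the benzylic carbon disfavours ionisation and so racemisation.

Step 3
Reactants: 4 (R)-2-[(R)-[3,5-bis(benzyloxy)phenoxy](phenyl)methyl]oxirane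
Product: 5 (2R,3R)-5,7-bis(benzyloxy)-2-phenylchroman-3-ol (2,3-cis)
Conditions: AuCl3 (5 mol%), AgOTf (15 mol%), ClCH2CH2Cl, rt
Reagents that add atoms: none
Why: Lewis acid-catalysed intramolecular Friedel–Crafts alkylation (epoxide–arene cyclisation): the activated epoxide is attacked at its unsubstituted carbon (6-endo) by the ring carbon ortho to the ether oxygen, which is activated by three oxygens and is the only one that can reach; no bond to C2 or C3 is broken, so the threo ether gives the 2,3-cis chromanol, a closure known for aryl ethers of 1-aryl-2,3-epoxypropanols.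

Step 4
Reactants: 5 (2R,3R)-5,7-bis(benzyloxy)-2-phenylchroman-3-ol
Product: 6 (2R,3R)-3,5,7-tris(benzyloxy)-2-phenylchroman
Conditions: NaH, BnBr, DMF, 0 °C → rt
Reagents that add atoms: benzyl bromide, BrCc1ccccc1
Why: Williamson etherification of the secondary alkoxide; it protects the C3 hydroxyl against the organometallic and Mitsunobu steps with a group that leaves in the final hydrogenolysis.

Step 5
Reactants: 6 (2R,3R)-3,5,7-tris(benzyloxy)-2-phenylchroman
Product: 7 (2R,3R)-3,5,7-tris(benzyloxy)-8-bromo-2-phenylchroman
Conditions: NBS (1.0 equiv), CH2Cl2, −78 °C → rt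
Reagents that add atoms: N-bromosuccinimide, O=C1CCC(=O)N1Br
Why: Electrophilic aromatic bromination; of the two free ring positions, C8 between O1 and the C7 ether is the more nucleophilic and should be brominated selectively at low temperature, as is usual for 5,7-dialkoxyflavans.

Step 6
Reactants: 8 2,4,6-trihydroxybenzaldehyde
Product: 9 2,4-bis(benzyloxy)-6-hydroxybenzaldehyde
Conditions: BnBr (2.05 equiv), K2CO3, DMF, 0 °C → rt
Reagents that add atoms: benzyl bromide, BrCc1ccccc1
Why: Williamson etherification; the para hydroxyl and one ortho hydroxyl are alkylated, while the last ortho hydroxyl, held in a hydrogen bond to the formyl group, reacts much more slowly, so two equivalents should stop at 9.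

Step 7
Reactants: 9 2,4-bis(benzyloxy)-6-hydroxybenzaldehyde
Product: 10 2-(allyloxy)-4,6-bis(benzyloxy)benzaldehyde
Conditions: allyl bromide, K2CO3, DMF, 50 °C
Reagents that add atoms: allyl bromide, C=CCBr
Why: Williamson etherification of the hydrogen-bonded hydroxyl under warmer conditions; the allyl group is inert to the aryllithium addition and is later removed under neutral conditions that spare benzyl ethers and the acid-labile carbinol.

Step 8
Reactants: 7 (2R,3R)-3,5,7-tris(benzyloxy)-8-bromo-2-phenylchroman; 10 2-(allyloxy)-4,6-bis(benzyloxy)benzaldehyde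
Product: 12 [2-(allyloxy)-4,6-bis(benzyloxy)phenyl][(2R,3R)-3,5,7-tris(benzyloxy)-2-phenylchroman-8-yl]methanol (both carbinol epimers), via aryllithium 11 (not isolated)
Conditions: n-BuLi, THF, −78 °C; then 10, −78 → 0 °C; then H2O
Reagents that add atoms: none
Why: Bromine–lithium exchange is faster than any deprotonation at −78 °C, and the 8-lithio species adds to the formyl group (1,2-addition); the carbinol centre forms as both epimers, which is harmless because it becomes trigonal in step 10, and the basic aqueous quench avoids ionising the product.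

Step 9
Reactants: 12 [2-(allyloxy)-4,6-bis(benzyloxy)phenyl][(2R,3R)-3,5,7-tris(benzyloxy)-2-phenylchroman-8-yl]methanol
Product: 13 [2,4-bis(benzyloxy)-6-hydroxyphenyl][(2R,3R)-3,5,7-tris(benzyloxy)-2-phenylchroman-8-yl]methanol (both carbinol epimers)
Conditions: Pd(PPh3)4 (5 mol%), morpholine (10 equiv), THF, rt
Reagents that add atoms: none
Why: Tsuji–Trost deallylation; zerovalent palladium ionises the allyl aryl ether to a π-allyl complex and the phenoxide, morpholine traps the allyl fragment, and the neutral conditions leave the benzyl ethers and the doubly activated carbinol untouched.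

Step 10
Reactants: 13 [2,4-bis(benzyloxy)-6-hydroxyphenyl][(2R,3R)-3,5,7-tris(benzyloxy)-2-phenylchroman-8-yl]methanol; 14 (tert-butyldimethylsilyloxy)acetaldehyde
Product: 18 (3R,4R)-5,7-bis(benzyloxy)-3-[(tert-butyldimethylsilyl)oxy]-4-[(2R,3R)-3,5,7-tris(benzyloxy)-2-phenylchroman-8-yl]chroman-2-ol (3,4-trans; both C2 anomers), via quinone methide 15 (not isolated), via enamine 16 (not isolated), via hydroxy aldehyde 17 (not isolated)
Conditions: 14 (3 equiv), (S)-α,α-diphenylprolinol trimethylsilyl ether (20 mol%), PhCO2H (20 mol%), CH2Cl2, 0 °C → rt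
Reagents that add atoms: none
Why: Benzoic acid ionises the doubly donor-stabilised carbinol of 13 (either epimer) and loss of water gives quinone methide 15, while the amine condenses with 14 to the E-enamine 16. The β-carbon of 16 adds to the exocyclic carbon C4 of 15 (Michael addition driven by rearomatisation of ring A), and hydrolysis of the catalyst-bound adduct returns the amine and gives hydroxy aldehyde 17. Ring C then closes by 6-exo-trig addition of the ring A hydroxyl to the formyl carbon (hemiacetal formation), giving lactol 18. The closest known reaction type is the amine/acid co-catalysed Michael addition–hemiacetalisation of aldehydes with ortho-quinone methides generated in situ from 2-[aryl(hydroxy)methyl]phenols, which gives trans-3,4-disubstituted chroman-2-ols. C3 is controlled by the catalyst: the diphenyl(silyloxy)methyl group shields one face of the s-trans enamine, and attack on the open face should give 3R, the same sense of induction as in additions of simple aldehydes to nitroalkenes. C4 is controlled by the relative orientation of the partners in the open transition state, with the quinone methide oxygen near the enamine nitrogen and the ring D group pointing away from the pyrrolidine; this leads to the syn adduct and hence the 3,4-trans lactol (4R). C2 of the lactol forms as both anomers, which does not matter because this centre is opened in step 11. The step needs a single quinone methide and catalyst control over the remote lower unit: only ring A has a free hydroxyl, ring D is fully etherified, and C2' and C3' lie five bonds from C4.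

Step 11
Reactants: 18 (3R,4R)-5,7-bis(benzyloxy)-3-[(tert-butyldimethylsilyl)oxy]-4-[(2R,3R)-3,5,7-tris(benzyloxy)-2-phenylchroman-8-yl]chroman-2-ol
Product: 20 (1S,2R,3R)-3-[2,4-bis(benzyloxy)-6-hydroxyphenyl]-2-[(tert-butyldimethylsilyl)oxy]-1-phenyl-3-[(2R,3R)-3,5,7-tris(benzyloxy)-2-phenylchroman-8-yl]propan-1-ol (1,2-anti), via magnesium phenoxide aldehyde 19 (not isolated)
Conditions: PhMgBr (4 equiv), THF, −78 → −30 °C; then H2O
Reagents that add atoms: phenylmagnesium bromide, Br[Mg]c1ccccc1
Why: The first equivalent of the Grignard reagent deprotonates the lactol, which opens to the aldehyde phenoxide 19, and a second equivalent adds to the formyl group; under Felkin–Anh (non-chelation) control, the bulky silyl ether being a poor ligand for magnesium, phenyl should enter anti to the α C–O bond and give the 1,2-anti diol; low temperature suppresses silyl migration and α-epimerisation.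

Step 12
Reactants: 20 (1S,2R,3R)-3-[2,4-bis(benzyloxy)-6-hydroxyphenyl]-2-[(tert-butyldimethylsilyl)oxy]-1-phenyl-3-[(2R,3R)-3,5,7-tris(benzyloxy)-2-phenylchroman-8-yl]propan-1-ol
Product: 21 (2R,3R,4R)-5,7-bis(benzyloxy)-3-[(tert-butyldimethylsilyl)oxy]-2-phenyl-4-[(2R,3R)-3,5,7-tris(benzyloxy)-2-phenylchroman-8-yl]chroman
Conditions: PPh3, DIAD, toluene, 0 °C → rt
Reagents that add atoms: none
Why: Intramolecular Mitsunobu etherification (6-exo-tet); the ring A hydroxyl displaces the activated benzylic hydroxyl with inversion, which converts the 1,2-anti diol into the 2,3-cis pyran, and because ring B is an unactivated phenyl the substitution should stay SN2; the C3 oxygen is silylated and cannot compete.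

Step 13
Reactants: 21 (2R,3R,4R)-5,7-bis(benzyloxy)-3-[(tert-butyldimethylsilyl)oxy]-2-phenyl-4-[(2R,3R)-3,5,7-tris(benzyloxy)-2-phenylchroman-8-yl]chroman
Product: 22 (2R,3R,4R)-5,7-bis(benzyloxy)-2-phenyl-4-[(2R,3R)-3,5,7-tris(benzyloxy)-2-phenylchroman-8-yl]chroman-3-ol
Conditions: TBAF, THF, 0 °C → rt
Reagents that add atoms: none
Why: Fluoride-induced cleavage of the silyl ether, driven by Si–F bond formation; the benzyl ethers, the interflavan bond and the stereocentres are not affected by these mild conditions.

Step 14
Reactants: 22 (2R,3R,4R)-5,7-bis(benzyloxy)-2-phenyl-4-[(2R,3R)-3,5,7-tris(benzyloxy)-2-phenylchroman-8-yl]chroman-3-ol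
Product: 23 (2R,3R,4R)-2-phenyl-4-[(2R,3R)-3,5,7-trihydroxy-2-phenylchroman-8-yl]chroman-3,5,7-triol
Conditions: H2 (1 atm), Pd(OH)2/C, THF/MeOH, rt
Reagents that add atoms: none
Why: Hydrogenolysis of the four aryl benzyl ethers and the one alkyl benzyl ether under neutral conditions; the ring ether bonds at C2 and C2' and the acid-labile C4–C8' bond should survive, and only toluene has to be removed from the polar hexol.

## Compound list

1 | rac-1-phenylprop-2-en-1-ol | OC(C=C)c1ccccc1 | starting material
2 | (S)-[(R)-oxiran-2-yl](phenyl)methanol | O[C@@H](c1ccccc1)[C@H]1CO1 | intermediate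
3 | 3,5-bis(benzyloxy)phenol | Oc1cc(OCc2ccccc2)cc(OCc2ccccc2)c1 | starting material
4 | (R)-2-[(R)-[3,5-bis(benzyloxy)phenoxy](phenyl)methyl]oxirane | c1(OCc2ccccc2)cc(OCc2ccccc2)cc(c1)O[C@H](c1ccccc1)[C@H]1CO1 | intermediate
5 | (2R,3R)-5,7-bis(benzyloxy)-2-phenylchroman-3-ol | c1c(OCc3ccccc3)cc(OCc3ccccc3)c2c1O[C@H](c1ccccc1)[C@H](O)C2 | intermediate
6 | (2R,3R)-3,5,7-tris(benzyloxy)-2-phenylchroman | c1c(OCc3ccccc3)cc(OCc3ccccc3)c2c1O[C@H](c1ccccc1)[C@H](OCc1ccccc1)C2 | intermediate
7 | (2R,3R)-3,5,7-tris(benzyloxy)-8-bromo-2-phenylchroman | Brc1c(OCc3ccccc3)cc(OCc3ccccc3)c2c1O[C@H](c1ccccc1)[C@H](OCc1ccccc1)C2 | intermediate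
8 | 2,4,6-trihydroxybenzaldehyde | O=Cc1c(O)cc(O)cc1O | starting material
9 | 2,4-bis(benzyloxy)-6-hydroxybenzaldehyde | O=Cc1c(O)cc(OCc2ccccc2)cc1OCc1ccccc1 | intermediate
10 | 2-(allyloxy)-4,6-bis(benzyloxy)benzaldehyde | O=Cc1c(OCC=C)cc(OCc2ccccc2)cc1OCc1ccccc1 | intermediate
11 | [(2R,3R)-3,5,7-tris(benzyloxy)-2-phenylchroman-8-yl]lithium | [Li]c1c(OCc3ccccc3)cc(OCc3ccccc3)c2c1O[C@H](c1ccccc1)[C@H](OCc1ccccc1)C2 | intermediate (not isolated)
12 | [2-(allyloxy)-4,6-bis(benzyloxy)phenyl][(2R,3R)-3,5,7-tris(benzyloxy)-2-phenylchroman-8-yl]methanol (carbinol epimers) | C=CCOc1cc(OCc2ccccc2)cc(OCc2ccccc2)c1C(O)c1c(OCc2ccccc2)cc(OCc2ccccc2)c2c1O[C@H](c1ccccc1)[C@H](OCc1ccccc1)C2 | intermediate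
13 | [2,4-bis(benzyloxy)-6-hydroxyphenyl][(2R,3R)-3,5,7-tris(benzyloxy)-2-phenylchroman-8-yl]methanol (carbinol epimers) | Oc1cc(OCc2ccccc2)cc(OCc2ccccc2)c1C(O)c1c(OCc2ccccc2)cc(OCc2ccccc2)c2c1O[C@H](c1ccccc1)[C@H](OCc1ccccc1)C2 | intermediate
14 | (tert-butyldimethylsilyloxy)acetaldehyde | O=CCO[Si](C)(C)C(C)(C)C | starting material
15 | 3,5-bis(benzyloxy)-6-{[(2R,3R)-3,5,7-tris(benzyloxy)-2-phenylchroman-8-yl]methylidene}cyclohexa-2,4-dien-1-one (double-bond geometry open) | O=C1C=C(OCc2ccccc2)C=C(OCc2ccccc2)C1=Cc1c(OCc2ccccc2)cc(OCc2ccccc2)c2c1O[C@H](c1ccccc1)[C@H](OCc1ccccc1)C2 | intermediate (not isolated)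
16 | (S)-1-[(E)-2-[(tert-butyldimethylsilyl)oxy]ethenyl]-2-[diphenyl(trimethylsilyloxy)methyl]pyrrolidine | C[Si](C)(C)OC(c1ccccc1)(c1ccccc1)[C@@H]1CCCN1/C=C/O[Si](C)(C)C(C)(C)C | intermediate (not isolated)
17 | (2R,3R)-3-[2,4-bis(benzyloxy)-6-hydroxyphenyl]-2-[(tert-butyldimethylsilyl)oxy]-3-[(2R,3R)-3,5,7-tris(benzyloxy)-2-phenylchroman-8-yl]propanal | Oc1cc(OCc2ccccc2)cc(OCc2ccccc2)c1[C@H](c1c(OCc2ccccc2)cc(OCc2ccccc2)c2c1O[C@H](c1ccccc1)[C@H](OCc1ccccc1)C2)[C@@H](O[Si](C)(C)C(C)(C)C)C=O | intermediate (not isolated)
18 | (3R,4R)-5,7-bis(benzyloxy)-3-[(tert-butyldimethylsilyl)oxy]-4-[(2R,3R)-3,5,7-tris(benzyloxy)-2-phenylchroman-8-yl]chroman-2-ol (C2 anomers) | C(c1ccccc1)Oc1cc(OCc3ccccc3)c2c(c1)OC(O)[C@H](O[Si](C)(C)C(C)(C)C)[C@H]2c1c(OCc3ccccc3)cc(OCc3ccccc3)c2c1O[C@H](c1ccccc1)[C@H](OCc1ccccc1)C2 | intermediate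
19 | bromomagnesium phenoxide of aldehyde 17 (ring-opened form of deprotonated 18) | Br[Mg]Oc1cc(OCc2ccccc2)cc(OCc2ccccc2)c1[C@H](c1c(OCc2ccccc2)cc(OCc2ccccc2)c2c1O[C@H](c1ccccc1)[C@H](OCc1ccccc1)C2)[C@@H](O[Si](C)(C)C(C)(C)C)C=O | intermediate (not isolated)
20 | (1S,2R,3R)-3-[2,4-bis(benzyloxy)-6-hydroxyphenyl]-2-[(tert-butyldimethylsilyl)oxy]-1-phenyl-3-[(2R,3R)-3,5,7-tris(benzyloxy)-2-phenylchroman-8-yl]propan-1-ol | Oc1cc(OCc2ccccc2)cc(OCc2ccccc2)c1[C@H](c1c(OCc2ccccc2)cc(OCc2ccccc2)c2c1O[C@H](c1ccccc1)[C@H](OCc1ccccc1)C2)[C@@H](O[Si](C)(C)C(C)(C)C)[C@@H](O)c1ccccc1 | intermediate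
21 | (2R,3R,4R)-5,7-bis(benzyloxy)-3-[(tert-butyldimethylsilyl)oxy]-2-phenyl-4-[(2R,3R)-3,5,7-tris(benzyloxy)-2-phenylchroman-8-yl]chroman | C(c1ccccc1)Oc1cc(OCc3ccccc3)c2c(c1)O[C@H](c1ccccc1)[C@H](O[Si](C)(C)C(C)(C)C)[C@H]2c1c(OCc3ccccc3)cc(OCc3ccccc3)c2c1O[C@H](c1ccccc1)[C@H](OCc1ccccc1)C2 | intermediate
22 | (2R,3R,4R)-5,7-bis(benzyloxy)-2-phenyl-4-[(2R,3R)-3,5,7-tris(benzyloxy)-2-phenylchroman-8-yl]chroman-3-ol | C(c1ccccc1)Oc1cc(OCc3ccccc3)c2c(c1)O[C@H](c1ccccc1)[C@H](O)[C@H]2c1c(OCc3ccccc3)cc(OCc3ccccc3)c2c1O[C@H](c1ccccc1)[C@H](OCc1ccccc1)C2 | intermediate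
23 | (2R,3R,4R)-2-phenyl-4-[(2R,3R)-3,5,7-trihydroxy-2-phenylchroman-8-yl]chroman-3,5,7-triol | Oc1cc(O)c2c(c1)O[C@H](c1ccccc1)[C@H](O)[C@H]2c1c(O)cc(O)c2c1O[C@H](c1ccccc1)[C@H](O)C2 | target

## Step count and least certain steps

Total step count: 14. Longest linear sequence: 12 steps (steps 1–5 and 8–14, from 1); the aldehyde branch (steps 6 and 7) joins at step 8.

**Step 10 (key step).** The most likely failure is poor control of the relative configuration at C4. The C5 benzyloxy group destabilises the usual geometry of the exocyclic double bond of 15, so the quinone methide may react from either geometry or as a freely rotating diarylmethyl cation, and then the orientation that gives the 3,4-trans lactol is no longer enforced. A second risk is slow C–C bond formation at the crowded C4, which leaves time for self-condensation of 14 and for acid-induced loss of ring D from 13.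

Fallback: form the C4–C8' bond on a finished ring C instead. The route sets out from 5 and, using 6 as the nucleophile, returns at 22. Oxidation of 5 at C4 with DDQ in the presence of ethylene glycol (CH2Cl2, rt) should give 5,7-bis(benzyloxy)-4-(2-hydroxyethoxy)-2-phenylchroman-3-ol F1 (2,3-cis, 3,4-trans, C2 and C3 as in 5). Treating F1 with TiCl4 in CH2Cl2/THF at 0 °C in the presence of excess 6 ionises the C4 ether, and C8 of 6 attacks the cyclic cation trans to the C3 hydroxyl, giving 22 directly. This is the established Lewis acid coupling of C4-activated benzylated flavan-3-ols; it bypasses steps 5 and 8–13, and its own weak point is competing attack through C6 of 6.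

**Step 11.** The most likely failure is erosion of facial selectivity in the Grignard addition. The very large diarylmethyl group on the α-carbon competes with the silyloxy group for the position anti to the incoming nucleophile, and residual magnesium chelation works in the same direction; both lead to the 1,2-syn epimer. Base-induced silyl migration to the new alkoxide is a further risk.

Fallback: use the syn epimer in a closure with retention instead of discarding it. The route sets out from 18 (same addition, no selectivity required) and returns at 21. The C1 epimer of 20, (1R,2R,3R)-3-[2,4-bis(benzyloxy)-6-hydroxyphenyl]-2-[(tert-butyldimethylsilyl)oxy]-1-phenyl-3-[(2R,3R)-3,5,7-tris(benzyloxy)-2-phenylchroman-8-yl]propan-1-ol F2, is separated. Its phenol is triflated chemoselectively (PhNTf2, K2CO3, CH2Cl2) to the aryl triflate of F2 F3. Palladium-catalysed intramolecular C–O coupling (Pd(OAc)2, 2-(di-tert-butylphosphino)-1,1'-binaphthyl, Cs2CO3, toluene, 70 °C; Buchwald–Hartwig-type etherification) then bonds the carbinol oxygen to the aryl carbon. C2 is not touched, so the syn diol gives the same 2,3-cis pyran 21 that the anti diol gives by inversion in step 12.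

**Step 12.** The most likely failure is slow activation of the hindered benzylic hydroxyl next to the silyloxy group, so that elimination toward the enol ether or intermolecular etherification overtakes the ring closure.

Fallback: an orthoester-mediated closure on the free diol. The route sets out from 20 and returns at 22. Desilylation (TBAF, THF) gives (1S,2R,3R)-3-[2,4-bis(benzyloxy)-6-hydroxyphenyl]-1-phenyl-3-[(2R,3R)-3,5,7-tris(benzyloxy)-2-phenylchroman-8-yl]propane-1,2-diol F4. Heating F4 with HC(OEt)3 and PPTS in ClCH2CH2Cl forms the cyclic orthoformate and from it a dioxolanylium ion, which the ring A hydroxyl opens at the benzylic carbon with inversion to give the C3 formate of 22 F5. Methanolysis (K2CO3, MeOH) then gives 22.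

**Step 8.** The most likely failure is proton transfer or simple non-reaction instead of addition, because the nucleophilic carbon of 11 has two ortho substituents and the formyl group of 10 is deactivated by three oxygen donors and flanked by two ortho ethers.

Fallback: reverse the polarity at C4. The route sets out from 7 (and 3) and returns at 13. Aryllithium 11, generated as in step 8, is quenched with DMF to give (2R,3R)-3,5,7-tris(benzyloxy)-2-phenylchroman-8-carbaldehyde F6. Phenol 3 is converted into its bromomagnesium phenoxide (EtMgBr, Et2O, then toluene/CH2Cl2) and combined with F6. Magnesium holds the phenoxide oxygen and the formyl oxygen in a six-membered transition state, so only an ortho carbon of 3 attacks (ortho-specific hydroxyalkylation of a magnesium phenoxide), and 13 forms directly with its free ring A hydroxyl. Steps 6, 7 and 9 then become unnecessary.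

## Further compounds

F1 | step 10 | 5,7-bis(benzyloxy)-4-(2-hydroxyethoxy)-2-phenylchroman-3-ol (2,3-cis, 3,4-trans; C2 and C3 as in 5) | C(c1ccccc1)Oc1cc(OCc3ccccc3)c2c(c1)O[C@H](c1ccccc1)[C@H](O)[C@H]2OCCO
F2 | step 11 | (1R,2R,3R)-3-[2,4-bis(benzyloxy)-6-hydroxyphenyl]-2-[(tert-butyldimethylsilyl)oxy]-1-phenyl-3-[(2R,3R)-3,5,7-tris(benzyloxy)-2-phenylchroman-8-yl]propan-1-ol (C1 epimer of 20, 1,2-syn) | Oc1cc(OCc2ccccc2)cc(OCc2ccccc2)c1[C@H](c1c(OCc2ccccc2)cc(OCc2ccccc2)c2c1O[C@H](c1ccccc1)[C@H](OCc1ccccc1)C2)[C@@H](O[Si](C)(C)C(C)(C)C)[C@H](O)c1ccccc1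
F3 | step 11 | aryl trifluoromethanesulfonate of F2 (phenol oxygen triflated, carbinol free) | FC(F)(F)S(=O)(=O)Oc1cc(OCc2ccccc2)cc(OCc2ccccc2)c1[C@H](c1c(OCc2ccccc2)cc(OCc2ccccc2)c2c1O[C@H](c1ccccc1)[C@H](OCc1ccccc1)C2)[C@@H](O[Si](C)(C)C(C)(C)C)[C@H](O)c1ccccc1
F4 | step 12 | (1S,2R,3R)-3-[2,4-bis(benzyloxy)-6-hydroxyphenyl]-1-phenyl-3-[(2R,3R)-3,5,7-tris(benzyloxy)-2-phenylchroman-8-yl]propane-1,2-diol | Oc1cc(OCc2ccccc2)cc(OCc2ccccc2)c1[C@H](c1c(OCc2ccccc2)cc(OCc2ccccc2)c2c1O[C@H](c1ccccc1)[C@H](OCc1ccccc1)C2)[C@@H](O)[C@@H](O)c1ccccc1
F5 | step 12 | (2R,3R,4R)-5,7-bis(benzyloxy)-2-phenyl-4-[(2R,3R)-3,5,7-tris(benzyloxy)-2-phenylchroman-8-yl]chroman-3-yl formate | C(c1ccccc1)Oc1cc(OCc3ccccc3)c2c(c1)O[C@H](c1ccccc1)[C@H](OC=O)[C@H]2c1c(OCc3ccccc3)cc(OCc3ccccc3)c2c1O[C@H](c1ccccc1)[C@H](OCc1ccccc1)C2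
F6 | step 8 | (2R,3R)-3,5,7-tris(benzyloxy)-2-phenylchroman-8-carbaldehyde | O=Cc1c(OCc3ccccc3)cc(OCc3ccccc3)c2c1O[C@H](c1ccccc1)[C@H](OCc1ccccc1)C2
A1 | alternative 1 | 5,7,5',7'-tetra-O-benzyl ether of 23 (both C3 hydroxyls free) | C(c1ccccc1)Oc1cc(OCc3ccccc3)c2c(c1)O[C@H](c1ccccc1)[C@H](O)[C@H]2c1c(OCc3ccccc3)cc(OCc3ccccc3)c2c1O[C@H](c1ccccc1)[C@H](O)C2
A2 | alternative 1 | 5,7-bis(benzyloxy)-2,3-epoxy-4-[5,7-bis(benzyloxy)-2,3-epoxychroman-8-yl]chroman, both epoxides on the face of the later C3 hydroxyls | C(c1ccccc1)Oc1cc(OCc3ccccc3)c2c(c1)O[C@@H]3O[C@@H]3[C@H]2c1c(OCc3ccccc3)cc(OCc3ccccc3)c2c1O[C@@H]3O[C@@H]3C2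
A3 | alternative 2 | 3,5,7,5',7'-penta-O-benzyl ether of 23 (C3' hydroxyl free) | C(c1ccccc1)Oc1cc(OCc3ccccc3)c2c(c1)O[C@H](c1ccccc1)[C@H](OCc1ccccc1)[C@H]2c1c(OCc3ccccc3)cc(OCc3ccccc3)c2c1O[C@H](c1ccccc1)[C@H](O)C2
A4 | alternative 2 | 3,5,7-tris(benzyloxy)-2-phenyl-4-{2,4-bis(benzyloxy)-6-[(R)-[(R)-oxiran-2-yl](phenyl)methoxy]phenyl}chroman, upper unit configured as in 23 | C(c1ccccc1)Oc1cc(OCc3ccccc3)c2c(c1)O[C@H](c1ccccc1)[C@H](OCc1ccccc1)[C@H]2c1c(OCc3ccccc3)cc(OCc3ccccc3)cc1O[C@H](c1ccccc1)[C@H]1CO1
A5 | alternative 3 | hexa-O-benzyl ether of 23 | C(c1ccccc1)Oc1cc(OCc3ccccc3)c2c(c1)O[C@H](c1ccccc1)[C@H](OCc1ccccc1)[C@H]2c1c(OCc3ccccc3)cc(OCc3ccccc3)c2c1O[C@H](c1ccccc1)[C@H](OCc1ccccc1)C2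
A6 | alternative 3 | 2-(benzyloxy)-3-[3,5-bis(benzyloxy)phenoxy]-3-phenyl-1-[(2R,3R)-3,5,7-tris(benzyloxy)-2-phenylchroman-8-yl]propan-1-ol (carbinol epimers; the two chain stereocentres as C3 and C2 of 23) | C(c1ccccc1)Oc1cc(OCc3ccccc3)cc(c1)O[C@H](c1ccccc1)[C@H](OCc1ccccc1)C(O)c1c(OCc3ccccc3)cc(OCc3ccccc3)c2c1O[C@H](c1ccccc1)[C@H](OCc1ccccc1)C2
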